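**Assumption:** uliginosin B has no stereocentre or stereogenic double bond, so the achiral structure in the SMILES is the only target and no stereocontrol is needed.

**Retrosynthetic overview**
- Cut the bond between the bridge CH2 and the filicinic ring: intermolecular Michael addition of isobutyrylfilicinic acid to a chromene ortho-quinone methide (the key C–C bond).
- The quinone methide is unmasked from a phenolic Mannich base, which puts the bridge carbon on C6 of the acylchromenediol.
- Pyran ring: propargyl ether Claisen/6π cascade on a bis-MOM acylphloroglucinol whose only free OH is the chelated one, which fixes the 8-acyl regiochemistry.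
- Filicinic ring: dearomative gem-dimethylation of the same acylphloroglucinol, itself made by Friedel–Crafts acylation of phloroglucinol.
- Ring order: aromatic ring (bought), then the filicinic ring by dearomatisation, then the pyran ring, then the methylene bridge.

**Route**

Step 1
Reactants: 1 phloroglucinol; 2 isobutyryl chloride
Product: 3 2-methyl-1-(2,4,6-trihydroxyphenyl)propan-1-one
Conditions: AlCl3 (4 equiv), PhNO2, 65 °C; then ice, 1 M HCl
Reagents that add atoms: none
Why: Friedel–Crafts C-acylation of the very electron-rich triol stops at the monoketone because the chelated acyl group deactivates the ring; no stereocentre is formed.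

Step 2
Reactants: 3 2-methyl-1-(2,4,6-trihydroxyphenyl)propan-1-one
Product: 4 3,5-dihydroxy-6,6-dimethyl-2-(2-methylpropanoyl)cyclohexa-2,4-dien-1-one (isobutyrylfilicinic acid)
Conditions: NaOMe (3 equiv), MeI (2.2 equiv), MeOH, 0 °C to rt; then 1 M HCl; chromatography
Reagents that add atoms: iodomethane, CI
Why: Dearomative double C-methylation of the phenoxide in a protic solvent puts both methyl groups on one ring carbon, giving the stable vinylogous acid; limiting MeI keeps mono- and trimethyl by-products down; no stereocentre is formed.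

Step 3
Reactants: 3 2-methyl-1-(2,4,6-trihydroxyphenyl)propan-1-one
Product: 5 1-[2-hydroxy-4,6-bis(methoxymethoxy)phenyl]-2-methylpropan-1-one
Conditions: MOMCl (2.2 equiv), iPr2NEt (3 equiv), CH2Cl2, 0 °C to rt
Reagents that add atoms: chloromethyl methyl ether, COCCl
Why: Selective O-alkylation (acetal protection) of the para OH and one ortho OH, because the remaining ortho OH is locked in a hydrogen bond to the ketone and is the least nucleophilic.

Step 4
Reactants: 5 1-[2-hydroxy-4,6-bis(methoxymethoxy)phenyl]-2-methylpropan-1-one; 6 3-chloro-3-methylbut-1-yne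
Product: 7 1-[2,4-bis(methoxymethoxy)-6-[(2-methylbut-3-yn-2-yl)oxy]phenyl]-2-methylpropan-1-one
Conditions: 6 (2.5 equiv), DBU (3 equiv), CuCl2·2H2O (1 mol %), MeCN, 0 °C to rt
Reagents that add atoms: none
Why: Copper-catalysed propargylic etherification through a copper acetylide alkylates even hindered, acidic phenols at the tertiary carbon, and the only free OH is the one ortho to the ketone.

Step 5
Reactants: 7 1-[2,4-bis(methoxymethoxy)-6-[(2-methylbut-3-yn-2-yl)oxy]phenyl]-2-methylpropan-1-one
Product: 11 1-[5,7-bis(methoxymethoxy)-2,2-dimethyl-2H-chromen-8-yl]-2-methylpropan-1-one, via allenyl dienone 8 (not isolated), via ortho-allenylphenol 9 (not isolated), via Z-dienone 10 (not isolated)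
Conditions: o-xylene, 140 °C, N2
Reagents that add atoms: none
Why: Aromatic propargyl Claisen rearrangement to the only free ortho carbon, tautomerisation, 1,5-hydrogen shift and oxa-6π electrocyclisation give the 2H-chromene with the ring oxygen next to the acyl carbon; the transient stereocentre of 8 is lost on enolisation.

Step 6
Reactants: 11 1-[5,7-bis(methoxymethoxy)-2,2-dimethyl-2H-chromen-8-yl]-2-methylpropan-1-one
Product: 12 1-(5,7-dihydroxy-2,2-dimethyl-2H-chromen-8-yl)-2-methylpropan-1-one
Conditions: 3 M aq HCl, MeOH, 50 °C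
Reagents that add atoms: none
Why: Acid-catalysed transacetalisation removes both MOM groups, while the chromene alkene, deactivated by the conjugated 8-acyl group, survives brief mild acid.

Step 7
Reactants: 12 1-(5,7-dihydroxy-2,2-dimethyl-2H-chromen-8-yl)-2-methylpropan-1-one
Product: 13 1-[6-[(dimethylamino)methyl]-5,7-dihydroxy-2,2-dimethyl-2H-chromen-8-yl]-2-methylpropan-1-one
Conditions: [CH2=NMe2]I (1.05 equiv), MeCN, rt; then sat. aq NaHCO3
Reagents that add atoms: N,N-dimethylmethyleneiminium iodide, C=[N+](C)C.[I-]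
Why: Mannich aminomethylation occurs at C6, the only free aromatic carbon and the one flanked by two hydroxyl groups; the ortho-hydroxybenzylamine is stable at rt.

Step 8
Reactants: 13 1-[6-[(dimethylamino)methyl]-5,7-dihydroxy-2,2-dimethyl-2H-chromen-8-yl]-2-methylpropan-1-one; 4 isobutyrylfilicinic acid
Product: 15 uliginosin B, via ortho-quinone methide 14 (not isolated)
Conditions: 4 (2 equiv), 1,4-dioxane, 90 °C, Ar, dark; then 1 M HCl wash; chromatography
Reagents that add atoms: none
Why: The acidic triketone 4 protonates the amine, heating expels Me2NH to give quinone methide 14, and the enolate carbon of 4 adds to its exocyclic CH2 in an intermolecular Michael addition that restores the aromatic ring; excess 4 suppresses double alkylation and no stereocentre is formed.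

**Compound list**
1 | phloroglucinol (benzene-1,3,5-triol) | Oc1cc(O)cc(O)c1 | starting material
2 | isobutyryl chloride (2-methylpropanoyl chloride) | CC(C)C(=O)Cl | starting material
3 | 2-methyl-1-(2,4,6-trihydroxyphenyl)propan-1-one | CC(C)C(=O)c1c(O)cc(O)cc1O | intermediate
4 | 3,5-dihydroxy-6,6-dimethyl-2-(2-methylpropanoyl)cyclohexa-2,4-dien-1-one (isobutyrylfilicinic acid, enol form of 2-isobutyryl-4,4-dimethylcyclohexane-1,3,5-trione) | CC(C)C(=O)C1=C(O)C=C(O)C(C)(C)C1=O | intermediate
5 | 1-[2-hydroxy-4,6-bis(methoxymethoxy)phenyl]-2-methylpropan-1-one | CC(C)C(=O)c1c(O)cc(OCOC)cc1OCOC | intermediate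
6 | 3-chloro-3-methylbut-1-yne | CC(C)(Cl)C#C | starting material
7 | 1-[2,4-bis(methoxymethoxy)-6-[(2-methylbut-3-yn-2-yl)oxy]phenyl]-2-methylpropan-1-one | CC(C)C(=O)c1c(OC(C)(C)C#C)cc(OCOC)cc1OCOC | intermediate
8 | 3,5-bis(methoxymethoxy)-6-(3-methylbuta-1,2-dien-1-yl)-2-(2-methylpropanoyl)cyclohexa-2,4-dien-1-one (racemic, transient) | CC(C)C(=O)C1=C(OCOC)C=C(OCOC)C(C=C=C(C)C)C1=O | intermediate
9 | 1-[2-hydroxy-4,6-bis(methoxymethoxy)-3-(3-methylbuta-1,2-dien-1-yl)phenyl]-2-methylpropan-1-one | CC(C)C(=O)c1c(O)c(C=C=C(C)C)c(OCOC)cc1OCOC | intermediate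
10 | (6Z)-3,5-bis(methoxymethoxy)-6-(3-methylbut-2-en-1-ylidene)-2-(2-methylpropanoyl)cyclohexa-2,4-dien-1-one | CC(C)C(=O)C1=C(OCOC)C=C(OCOC)/C(=C/C=C(C)C)C1=O | intermediate
11 | 1-[5,7-bis(methoxymethoxy)-2,2-dimethyl-2H-chromen-8-yl]-2-methylpropan-1-one | CC(C)C(=O)c1c(OCOC)cc(OCOC)c2C=CC(C)(C)Oc12 | intermediate
12 | 1-(5,7-dihydroxy-2,2-dimethyl-2H-chromen-8-yl)-2-methylpropan-1-one | CC(C)C(=O)c1c(O)cc(O)c2C=CC(C)(C)Oc12 | intermediate
13 | 1-[6-[(dimethylamino)methyl]-5,7-dihydroxy-2,2-dimethyl-2H-chromen-8-yl]-2-methylpropan-1-one | CC(C)C(=O)c1c(O)c(CN(C)C)c(O)c2C=CC(C)(C)Oc12 | intermediate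
14 | 5-hydroxy-2,2-dimethyl-6-methylidene-8-(2-methylpropanoyl)-2H-chromen-7(6H)-one | CC(C)C(=O)C1=C2OC(C)(C)C=CC2=C(O)C(=C)C1=O | intermediate
15 | uliginosin B: 3,5-dihydroxy-4-{[5,7-dihydroxy-2,2-dimethyl-8-(2-methylpropanoyl)-2H-chromen-6-yl]methyl}-6,6-dimethyl-2-(2-methylpropanoyl)cyclohexa-2,4-dien-1-one (achiral) | CC(C)C(=O)C1=C(O)C(Cc2c(O)c3c(c(C(=O)C(C)C)c2O)OC(C)(C)C=C3)=C(O)C(C)(C)C1=O | target

**Summary**
Total step count: 8.
Longest linear sequence: 7 steps (1 to 3 to 5 to 7 to 11 to 12 to 13 to 15; compound 4 joins at step 8 after 2 steps from 1).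

**Steps most likely to fail and their fallbacks**

Step 2 (gem-dimethylation: mono-, tri- and O-methyl by-products). The fallback sets out from 3 and comes back at 4. A second Friedel–Crafts acylation of 3 with 2 (AlCl3, PhNO2) gives 1,1'-(2,4,6-trihydroxy-1,3-phenylene)bis(2-methylpropan-1-one) F1, which has only one free ring carbon. NaOMe/MeI can therefore only gem-dimethylate that carbon, giving 3,5-dihydroxy-6,6-dimethyl-2,4-bis(2-methylpropanoyl)cyclohexa-2,4-dien-1-one F2. Exhaustive acid retro-Claisen deacylation (80% aq H2SO4, 80 °C) gives filicinic acid F3, which needs no selectivity. Mono-C-acylation of F3 with 2 (1 equiv, AlCl3, PhNO2) returns to 4.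

Step 4 (O-alkylation of a hindered, chelated phenol at a tertiary propargylic carbon). The fallback sets out from 3 and comes back at 12, dropping the protecting groups. Unprotected 3 is condensed with 3-methylbut-2-enal (ethylenediammonium diacetate 10 mol %, toluene, reflux). This Knoevenagel-type aldol condensation gives the vinyl quinone methide (6Z)-3,5-dihydroxy-6-(3-methylbut-2-en-1-ylidene)-2-(2-methylpropanoyl)cyclohexa-2,4-dien-1-one F4. Oxa-6π closure through the oxygen next to the acyl carbon gives 12; material closed through the para oxygen is removed by chromatography.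

Step 8 (bridge formation: double alkylation of 4, or slow amine loss from 13). The fallback sets out from 4 and 12 and comes back at 15, with the roles of the two halves reversed. Compound 4 is aminomethylated with [CH2=NMe2]I (MeCN, rt) to the betaine 4-[(dimethylamino)methyl]-3,5-dihydroxy-6,6-dimethyl-2-(2-methylpropanoyl)cyclohexa-2,4-dien-1-one F5. Warming F5 with excess 12 (dioxane, 80 °C) releases the exo-methylene triketone 5-hydroxy-4,4-dimethyl-2-methylidene-6-(2-methylpropanoyl)cyclohex-5-ene-1,3-dione F6. F6 is trapped at C6 of 12 in a Friedel–Crafts-type Michael addition to give 15.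

Further compounds
F1 | step 2 | 1,1'-(2,4,6-trihydroxy-1,3-phenylene)bis(2-methylpropan-1-one) | CC(C)C(=O)c1c(O)cc(O)c(C(=O)C(C)C)c1O
F2 | step 2 | 3,5-dihydroxy-6,6-dimethyl-2,4-bis(2-methylpropanoyl)cyclohexa-2,4-dien-1-one | CC(C)C(=O)C1=C(O)C(C(=O)C(C)C)=C(O)C(C)(C)C1=O
F3 | step 2 | filicinic acid (3,5-dihydroxy-4,4-dimethylcyclohexa-2,5-dien-1-one) | CC1(C)C(O)=CC(=O)C=C1O
F4 | step 4 | (6Z)-3,5-dihydroxy-6-(3-methylbut-2-en-1-ylidene)-2-(2-methylpropanoyl)cyclohexa-2,4-dien-1-one | CC(C)C(=O)C1=C(O)C=C(O)/C(=C/C=C(C)C)C1=O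
F5 | step 8 | 4-[(dimethylamino)methyl]-3,5-dihydroxy-6,6-dimethyl-2-(2-methylpropanoyl)cyclohexa-2,4-dien-1-one | CC(C)C(=O)C1=C(O)C(CN(C)C)=C(O)C(C)(C)C1=O
F6 | step 8 | 5-hydroxy-4,4-dimethyl-2-methylidene-6-(2-methylpropanoyl)cyclohex-5-ene-1,3-dione | CC(C)C(=O)C1=C(O)C(C)(C)C(=O)C(=C)C1=O
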